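## Structural features

Prosogerin D is a flavone. A benzene ring A is fused to a 4-pyranone ring C through the C4a–C8a bond, and a 3,4,5-trimethoxyphenyl ring B is joined to C2 of ring C by one C–C bond. The molecule is planar and has no stereocentre. The stereocentres that arise on the way (C4a and C8a, adjacent at the ring fusion, and C6 next to the C7 carbonyl) are therefore transient and only have to be erased again. Ring A carries two neighbouring oxygens that differ: a methyl ether at C6 and a free hydroxyl at C7, which is para to C4a. The real difficulty is to place these two oxygens at C6 and C7 and to tell them apart without a late, regiochemically ambiguous methylation or substitution on an electron-rich arene. Sensitive points are the phenol and the electron-rich ring B towards oxidants, and the C2=C3 enone of ring C towards nucleophiles. In every partly saturated precursor the O1–C8a bond is also at risk: it can be lost by β-elimination as soon as C8a is sp3 and a carbonyl group sits two carbons away. The key step uses the fact that the fusion bond C4a–C8a is also a C=C bond of a 4-pyranone. With an ester on C4a it is a doubly activated dienophile, C5–C8 are the four carbons of a butadiene, and a siloxy group on the diene carbon that becomes C7 brings in the C7 oxygen and leaves C6 as the nucleophilic carbon for methoxylation.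

## Logic of the disconnections

**12 back to 11.** No skeletal bond is cut. Two hydrogens are returned to C5 and C6, so that ring A becomes the keto form of a 5,6-dihydrophenol. The free phenol then appears only in the last step and by the easiest kind of oxidation, the dehydrogenation of a dihydroarene. The gain is that an arene substitution problem becomes functional-group chemistry on a cyclohexanone. The forward step must stop at the phenol and must spare the methoxy groups and ring B.

**11 back to 10.** The bond from C4a to the carboxyl carbon and the C8a–H bond are restored. The carboxyl group is what makes the pyranone a dienophile, so it must be present in the adduct and leave afterwards. As an allyl ester it can leave under neutral palladium catalysis with formation of the C4a=C8a double bond. The gain is that 10 is the direct oxidation product of the cycloadduct and that O1 is locked on an sp2 carbon at the moment the ester departs. The forward step demands loss of the hydrogen from C8a rather than from C5, and it must be faster than allyl transfer to carbon or β-elimination of O1.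

**10 back to 9.** The C6–OMe bond is cut. C6 is the nucleophilic carbon of the enol ether in 9, so the oxygen can enter by electrophilic oxidation in methanol and is a methyl ether from the start, while the C7 oxygen remains a carbonyl. The gain is that the two oxygens of ring A never have to be differentiated as phenols. The forward step needs an oxidant that attacks only the enol ether, and the enol ether must not be hydrolysed before it is oxidised.

**9 back to 6 and 8.** The bonds C4a–C5 and C8–C8a are cut, which removes ring A and both transient stereocentres in one operation. The cut is made here because the C2=C3 bond of 6 is activated by a ketone and an ester, and the polarisation of 8 decides where the oxygen ends up. The gain is the largest of the route: a bicyclic, oxygenated core falls apart into a monocyclic pyranone and a four-carbon diene. The forward step must select the ester-bearing double bond of 6, orient 8 so that its siloxy carbon becomes C7, and keep the silyl enol ether intact.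

**6 back to 3 and 4 (through 5).** Two bonds of the pyranone are cut: the ring O–CH bond (later O1–C8a) and the C–C bond between the aroyl carbon and the methylene carbon (later C2–C3). This separates ring B as an acid chloride from a four-carbon enaminone that already holds the ester and the future C8a. The forward step needs C-acylation of the methyl ketone enolate of 3 and an acid-induced ring closure with loss of the amine.

**3 back to 1 and 2, and 8 back to 7.** In 3 the C=C bond between C2 of the keto ester and the aminomethylene carbon (later C4a–C8a) is cut. Because 1 has only one doubly activated methylene, the position of this carbon is fixed before any further carbonyl group is present. In 8 the O–Si bond is cut, leading to the enone 7. Both forward steps are condensations on commercial materials.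

## Other disconnections considered

**Alternative 1:** The cut runs through ring C at C4–C4a and O1–C2; ring A is bought as a phenol ether. In the forward key step the aryl 3-chloropropargyl ether A2 is heated in N,N-diethylaniline. A Claisen rearrangement to an ortho-allenyl dienone, enolisation, a 1,5-hydrogen shift and an oxa-6π electrocyclisation should give the 4-chloro-2H-chromene A1.
- In its favour: the two oxygens of ring A arrive already differentiated (methyl and benzyl ether), so ring A needs no oxidation at all. On this point the alternative is better than the chosen plan. The ring construction is metal-free, and the chlorine marks C4 for the later carbonyl.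
- Against it here: the ether oxygen has two non-equivalent ortho positions, and only sterics favour the one that becomes C4a. The propargylic C–O bond of A2 is also benzylic to an electron-rich aryl group and may ionise at the temperature of the rearrangement. A1 has the wrong oxidation level at C2 and C4, so hydrolysis of the vinyl chloride, dehydrogenation and debenzylation must follow.
- Comparison: both key steps are thermal pericyclic reactions of comparable standing, and both need about three further operations; on these two points the plans are equal. The chosen plan fixes its regiochemistry electronically instead of sterically and needs no protecting group on the phenol. Alternative 1 needs more steps before its key step.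

**Alternative 2:** The cut removes three bonds of ring A (C5–C6, C4a–C8a and C8–C8a). In the forward key step the zerovalent chromium carbene complex A4, (CO)5Cr=C(OMe)C(OtBu)=CH2, is heated with the terminal alkyne of the diyne A5. A benzannulation with insertion of one CO should give the phenol A3, in which the carbene carbon has become C6 (OMe), the vinyl carbons C7 (OtBu) and C8, and the CO carbon C8a.
- In its favour: ring A is built de novo with both oxygens differentiated and arrives aromatic, so no dehydrogenation is needed afterwards; on redox economy after the key step it is better than the chosen plan. The regiochemistry with a terminal alkyne is reliable, which makes it the equal of the chosen plan on that point.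
- Against it here: stoichiometric chromium carbonyl chemistry and a sensitive alkoxyvinyl carbene complex are required. The second, aryl-substituted alkyne of A5 must stay out of the reaction. A3 is a 4-methoxyphenol that is easily oxidised to a quinone during decomplexation. Four operations still follow: desilylation, oxidation to the ynone, 6-endo closure of ring C in competition with 5-exo closure, and removal of the tert-butyl group.
- Comparison: structurally both plans construct ring A and differentiate the oxygens through the reagents. Mechanistically the chosen plan uses a catalytic main-group Lewis acid instead of a stoichiometric transition-metal template. Counting the preparation of A4 and A5, the chosen plan is clearly shorter.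

**Alternative 3:** The cut is the single bond O1–C8a. In the forward key step the diketone phenol A7 is oxidised at a graphite anode (constant current, undivided cell, hexafluoroisopropanol, Bu4NBF4). The enol oxygen of the 1,3-diketone should attack the oxidised ring A para to the phenol and close ring C to give the 6-hydroxyflavone A6.
- In its favour: A7 comes from a Claisen condensation of two simple aryl carbonyl compounds, the oxidant is the electrode, and no oxygen has to be pre-installed at C8a. On step count to the flavone skeleton and on reagent waste it is better than the chosen plan.
- Against it here: the positions ortho and para to the phenol are both activated and both lie next to the tether, so the angular isomer can form. The central carbon of the diketone can attack instead of the oxygen. Ring B and the product, a para-alkoxyphenol, are themselves oxidisable. O-methylation at C6 and debenzylation must follow, so the differentiation of the two oxygens rests on a protecting group.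
- Comparison: structurally it is the most direct plan. Mechanistically its regiochemistry depends on the charge distribution of a phenoxonium ion, whereas the chosen plan relies on orbital-controlled cycloaddition and on the fixed polarity of an enol ether. With the two end-game operations the step counts are about equal, and the chosen plan carries the lower regiochemical risk.

Key step: step 4

Remark on the chemistry: the ester alkyl group is treated as a spectator and is allyl instead of methyl throughout. The bonds formed, the ring closed and the skeletons of 6 and 9 are unchanged. An atom-by-atom re-derivation of the adduct (cis fusion, siloxy carbon = C7) showed no structural error to correct.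

Two further design points follow from this:
- **Allyl ester.** Removing a methyl ester from the quaternary C4a needs hot chloride in DMSO, applied to a ketone that has O1 on its β-carbon. That invites opening of ring C, and two dehydrogenations would still be required afterwards. The allyl ester leaves under neutral palladium catalysis and creates the C4a=C8a bond as it goes.
- **Aminomethylene carbon first.** The aminomethylene carbon is installed before the 1,3-diketone exists, so there is no question of which methylene condenses.

## Route

**Step 1**
Reactants: 1 allyl acetoacetate (prop-2-en-1-yl 3-oxobutanoate); 2 N,N-dimethylformamide dimethyl acetal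
Product: 3 allyl 2-[(dimethylamino)methylidene]-3-oxobutanoate
Conditions: 2 (1.1 equiv), neat, rt → 40 °C; evaporate
Reagents that add atoms: none
Why: Condensation of an active methylene compound with an amide acetal; C2 of the β-keto ester is the only doubly activated position, so the aminomethylene carbon (the future C8a) is fixed next to the ester.

**Step 2**
Reactants: 3 allyl 2-[(dimethylamino)methylidene]-3-oxobutanoate; 4 3,4,5-trimethoxybenzoyl chloride
Product: 6 allyl 4-oxo-6-(3,4,5-trimethoxyphenyl)-4H-pyran-3-carboxylate, via acylated enaminone 5 (not isolated)
Conditions: LiN(SiMe3)2 (2.5 equiv), THF, −78 °C; then 3 M HCl, Et2O, rt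
Reagents that add atoms: none
Why: Deprotonation of the methyl ketone of the vinylogous carbamate and C-acylation by the acid chloride (Claisen-type acylation, the second equivalent of base holding the 1,3-diketone as its enolate); acid then drives addition–elimination of the enol oxygen at the aminomethylene carbon with loss of dimethylamine, a standard 4-pyranone ring closure.

**Step 3**
Reactants: 7 methyl vinyl ketone
Product: 8 2-(tert-butyldimethylsilyloxy)buta-1,3-diene
Conditions: TBSOTf (1.05 equiv), Et3N (1.5 equiv), CH2Cl2, 0 °C
Reagents that add atoms: tert-butyldimethylsilyl trifluoromethanesulfonate (TBSOTf), CC(C)(C)[Si](C)(C)OS(=O)(=O)C(F)(F)F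
Why: Soft enolisation of an enone with a silyl triflate and an amine traps the cross-conjugated enol as its silyl ether; the tert-butyldimethylsilyl group is chosen because its enol ethers tolerate ZnCl2 and chromatography better than trimethylsilyl ones.

**Step 4**
Reactants: 6 allyl 4-oxo-6-(3,4,5-trimethoxyphenyl)-4H-pyran-3-carboxylate; 8 2-(tert-butyldimethylsilyloxy)buta-1,3-diene
Product: 9 allyl (4aR*,8aR*)-7-(tert-butyldimethylsilyloxy)-4-oxo-2-(3,4,5-trimethoxyphenyl)-4a,5,8,8a-tetrahydro-4H-chromene-4a-carboxylate (cis-fused, racemic)
Conditions: 8 (2.5 equiv), ZnCl2 (1.0 equiv, 1 M in Et2O), CH2Cl2, 0 °C → rt; Et3N quench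
Reagents that add atoms: none
Why: This is a normal-electron-demand Diels-Alder reaction: the C2=C3 bond of 6 carries both the ring ketone and the ester, ZnCl2 chelates these two carbonyl groups and lowers the LUMO of that bond only, and the electron-rich diene 8 adds across it in a concerted but asynchronous [4+2] process in which the C8–C8a bond runs ahead of the C4a–C5 bond. The closest known reaction type is the Lewis-acid-promoted cycloaddition of 3-alkoxycarbonyl chromones and 4-pyranones with 2-siloxydienes. Ring A is closed by the cycloaddition itself, with two sigma bonds formed suprafacially on both partners to give a six-membered carbocycle fused at C4a–C8a; if the process became stepwise it would be a Mukaiyama–Michael addition at C8a followed by six-membered closure of the chelated keto ester enolate onto the siloxyallyl cation, with the same outcome. The stereocentres C4a and C8a are set together because both new bonds form on one face of the planar pyranone, so the ester and the 8a-hydrogen are cis; 8 has no terminal substituents, so there is no endo/exo question, and the adduct is racemic. Site selectivity for the ester-bearing double bond over the aryl-substituted one is secured by the double activation and the chelation. The regiochemistry that places the siloxy carbon para to C4a is secured by the large HOMO coefficient at the CH2 next to the siloxy carbon of 8 and the large LUMO coefficient at the oxygen-bearing β-carbon of 6. Survival of the enol ether is secured by the robust silyl group, the mild Lewis acid and the amine quench.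

**Step 5**
Reactants: 9 allyl (4aR*,8aR*)-7-(tert-butyldimethylsilyloxy)-4-oxo-2-(3,4,5-trimethoxyphenyl)-4a,5,8,8a-tetrahydro-4H-chromene-4a-carboxylate
Product: 10 allyl (4aR*,8aR*)-6-methoxy-4,7-dioxo-2-(3,4,5-trimethoxyphenyl)-5,6,7,8-tetrahydro-4H-chromene-4a(8aH)-carboxylate (mixture of C6 epimers)
Conditions: PhI(OAc)2 (1.1 equiv), BF3·OEt2 (1.2 equiv), MeOH/CH2Cl2, −40 → 0 °C
Reagents that add atoms: methanol, CO
Why: Hypervalent-iodine α-methoxylation of a silyl enol ether: the enol ether attacks the trivalent iodine through C6, and methanol displaces iodobenzene from the α-iodanyl ketone, giving the C7 ketone and the C6–OMe bond. The configuration at C6 is not controlled and need not be, because C6 becomes aromatic; the quaternary C4a keeps any reversible opening of ring C harmless at this stage.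

**Step 6**
Reactants: 10 allyl (4aR*,8aR*)-6-methoxy-4,7-dioxo-2-(3,4,5-trimethoxyphenyl)-5,6,7,8-tetrahydro-4H-chromene-4a(8aH)-carboxylate
Product: 11 6-methoxy-2-(3,4,5-trimethoxyphenyl)-5,6-dihydro-4H-chromene-4,7(8H)-dione (racemic)
Conditions: Pd(OAc)2 (10 mol %), PPh3 (10 mol %), MeCN, 80 °C
Reagents that add atoms: none
Why: Tsuji decarboxylation–dehydrogenation of an α,α-disubstituted allyl β-keto ester: zerovalent palladium formed in situ ionises the allyl ester, the β-keto carboxylate loses CO2, and the palladium enolate at C4a undergoes β-hydride elimination of the hydridic, oxygen-bearing C8a–H, which is cis to the departing ester, releasing propene. The 4-pyranone is restored, C4a and C8a become sp2, and O1 can no longer be lost by β-elimination.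

**Step 7**
Reactants: 11 6-methoxy-2-(3,4,5-trimethoxyphenyl)-5,6-dihydro-4H-chromene-4,7(8H)-dione
Product: 12 Prosogerin D, 7-hydroxy-6-methoxy-2-(3,4,5-trimethoxyphenyl)-4H-chromen-4-one
Conditions: DDQ (1.1 equiv), 1,4-dioxane, rt
Reagents that add atoms: none
Why: Quinone dehydrogenation of a dihydroarene: ring A of 11 is the keto tautomer of a 5,6-dihydrophenol, DDQ takes hydride from C5 or C6 of the enol form and loss of a proton gives the phenol. The C6 stereocentre disappears, and the electron-poor 7-hydroxychromone should resist further oxidation.

## Compound list

1 | allyl acetoacetate (prop-2-en-1-yl 3-oxobutanoate) | C=CCOC(=O)CC(C)=O | starting material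
2 | N,N-dimethylformamide dimethyl acetal | COC(OC)N(C)C | starting material
3 | allyl 2-[(dimethylamino)methylidene]-3-oxobutanoate (interconverting E/Z push–pull enaminone, geometry not specified) | C=CCOC(=O)C(=CN(C)C)C(C)=O | intermediate
4 | 3,4,5-trimethoxybenzoyl chloride | COc1cc(C(=O)Cl)cc(OC)c1OC | starting material
5 | allyl 2-[(dimethylamino)methylidene]-3,5-dioxo-5-(3,4,5-trimethoxyphenyl)pentanoate (geometry not specified) | C=CCOC(=O)C(=CN(C)C)C(=O)CC(=O)c1cc(OC)c(OC)c(OC)c1 | intermediate (not isolated)
6 | allyl 4-oxo-6-(3,4,5-trimethoxyphenyl)-4H-pyran-3-carboxylate | C=CCOC(=O)c1coc(-c2cc(OC)c(OC)c(OC)c2)cc1=O | intermediate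
7 | methyl vinyl ketone | C=CC(C)=O | starting material
8 | 2-(tert-butyldimethylsilyloxy)buta-1,3-diene | C=CC(=C)O[Si](C)(C)C(C)(C)C | intermediate
9 | allyl (4aR*,8aR*)-7-(tert-butyldimethylsilyloxy)-4-oxo-2-(3,4,5-trimethoxyphenyl)-4a,5,8,8a-tetrahydro-4H-chromene-4a-carboxylate (cis-fused, racemic, one enantiomer drawn) | C=CCOC(=O)[C@]12CC=C(O[Si](C)(C)C(C)(C)C)C[C@H]1OC(c1cc(OC)c(OC)c(OC)c1)=CC2=O | intermediate
10 | allyl (4aR*,8aR*)-6-methoxy-4,7-dioxo-2-(3,4,5-trimethoxyphenyl)-5,6,7,8-tetrahydro-4H-chromene-4a(8aH)-carboxylate (cis-fused, racemic, both C6 epimers) | C=CCOC(=O)[C@]12CC(OC)C(=O)C[C@H]1OC(c1cc(OC)c(OC)c(OC)c1)=CC2=O | intermediate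
11 | 6-methoxy-2-(3,4,5-trimethoxyphenyl)-5,6-dihydro-4H-chromene-4,7(8H)-dione (racemic at C6) | COC1CC2=C(CC1=O)OC(c1cc(OC)c(OC)c(OC)c1)=CC2=O | intermediate
12 | Prosogerin D, 7-hydroxy-6-methoxy-2-(3,4,5-trimethoxyphenyl)-4H-chromen-4-one (no stereocentre) | COc1cc2c(=O)cc(-c3cc(OC)c(OC)c(OC)c3)oc2cc1O | target

## Summary and risk assessment

Total step count: 7. Longest linear sequence: 6 steps (1 → 3 → 6 → 9 → 10 → 11 → 12); the diene 8 is made in one side step from 7.

Least certain steps:

**Step 4 (key step).** The mono-oxygenated diene may add too slowly to a dienophile whose β-carbon bears a donor oxygen. The Lewis acid may then desilylate or oligomerise the diene. A stepwise Michael addition is also possible, with opening of ring C by β-elimination from the chelated enolate before the second bond closes. The fallback sets out from 6 and comes back to the route at 12.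
- 6 would be heated without Lewis acid (toluene, 80–110 °C) with the more reactive 1-methoxy-3-(trimethylsilyloxy)buta-1,3-diene. This diene bonds through its CH2 terminus to the same β-carbon and should give the cis-fused adduct allyl 5-methoxy-4-oxo-2-(3,4,5-trimethoxyphenyl)-7-(trimethylsilyloxy)-4a,5,8,8a-tetrahydro-4H-chromene-4a-carboxylate F1.
- Methoxylation as in step 5 would give allyl 5,6-dimethoxy-4,7-dioxo-2-(3,4,5-trimethoxyphenyl)-5,6,7,8-tetrahydro-4H-chromene-4a(8aH)-carboxylate F2.
- Brief acid treatment (TsOH, CH2Cl2) should eliminate methanol from C5 and give the enone allyl 6-methoxy-4,7-dioxo-2-(3,4,5-trimethoxyphenyl)-8,8a-dihydro-4H-chromene-4a(7H)-carboxylate F3.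
- The conditions of step 6 would then remove the ester with formation of C4a=C8a. The resulting cyclohexadienone is the keto tautomer of 12, so one oxidation is replaced by an elimination and no quinone is needed.

**Step 6.** Three processes can compete with the wanted β-hydride elimination: loss of a hydrogen from C5 instead of C8a, reductive elimination that transfers the allyl group to C4a, and proton transfer to the enolate followed by β-elimination of O1 through the C7 ketone. The fallback sets out from 10 and comes back at 12.
- The ester would be removed reductively (Pd(PPh3)4 cat., HCO2H/Et3N with the acid in slight excess, THF, rt) to give 6-methoxy-2-(3,4,5-trimethoxyphenyl)-4a,5,6,8a-tetrahydro-4H-chromene-4,7(8H)-dione F4.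
- F4 would then be dehydrogenated twice (DDQ, 2.2 equiv, dioxane, 80 °C). The first dehydrogenation should occur at the oxygen-bearing C8a–H, as in the conversion of flavanones into flavones.

**Step 5.** The acid may protodesilylate the enol ether to the unfunctionalised C7 ketone before oxidation. The iodanyl intermediate may eliminate to the enone instead of being substituted. The trivalent iodine reagent may also oxidise ring B. The fallback sets out from 9 and comes back at 10.
- A Rubottom oxidation (mCPBA, NaHCO3, CH2Cl2, 0 °C; then HF·pyridine, MeCN) would give allyl 6-hydroxy-4,7-dioxo-2-(3,4,5-trimethoxyphenyl)-5,6,7,8-tetrahydro-4H-chromene-4a(8aH)-carboxylate F5.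
- F5 would be methylated without strong base (Me3OBF4, 2,6-di-tert-butyl-4-methylpyridine, CH2Cl2) to give 10.

**Step 2.** The amide base may attack the acid chloride, the enolate may be acylated on oxygen instead of carbon, and ring closure may be incomplete. The fallback sets out from 1 and comes back at 6.
- The dianion of 1 (LiN(iPr)2, 2.2 equiv, THF, −78 → 0 °C) would be acylated at its terminal carbon with methyl 3,4,5-trimethoxybenzoate to give allyl 3,5-dioxo-5-(3,4,5-trimethoxyphenyl)pentanoate F6.
- Condensation of F6 with 2 (toluene, rt → 60 °C) and acid treatment would give 6 through 5. The price is that the site of condensation is then no longer fixed in advance.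

## Further compounds

F1 | step 4 | allyl 5-methoxy-4-oxo-2-(3,4,5-trimethoxyphenyl)-7-(trimethylsilyloxy)-4a,5,8,8a-tetrahydro-4H-chromene-4a-carboxylate (cis-fused, racemic, C5 configuration not specified) | C=CCOC(=O)[C@]12C(OC)C=C(O[Si](C)(C)C)C[C@H]1OC(c1cc(OC)c(OC)c(OC)c1)=CC2=O
F2 | step 4 | allyl 5,6-dimethoxy-4,7-dioxo-2-(3,4,5-trimethoxyphenyl)-5,6,7,8-tetrahydro-4H-chromene-4a(8aH)-carboxylate (cis-fused, racemic, C5 and C6 not specified) | C=CCOC(=O)[C@]12C(OC)C(OC)C(=O)C[C@H]1OC(c1cc(OC)c(OC)c(OC)c1)=CC2=O
F3 | step 4 | allyl 6-methoxy-4,7-dioxo-2-(3,4,5-trimethoxyphenyl)-8,8a-dihydro-4H-chromene-4a(7H)-carboxylate (cis-fused, racemic) | C=CCOC(=O)[C@]12C=C(OC)C(=O)C[C@H]1OC(c1cc(OC)c(OC)c(OC)c1)=CC2=O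
F4 | step 6 | 6-methoxy-2-(3,4,5-trimethoxyphenyl)-4a,5,6,8a-tetrahydro-4H-chromene-4,7(8H)-dione (mixture of diastereomers, racemic) | COC1CC2C(CC1=O)OC(c1cc(OC)c(OC)c(OC)c1)=CC2=O
F5 | step 5 | allyl 6-hydroxy-4,7-dioxo-2-(3,4,5-trimethoxyphenyl)-5,6,7,8-tetrahydro-4H-chromene-4a(8aH)-carboxylate (cis-fused, racemic, both C6 epimers) | C=CCOC(=O)[C@]12CC(O)C(=O)C[C@H]1OC(c1cc(OC)c(OC)c(OC)c1)=CC2=O
F6 | step 2 | allyl 3,5-dioxo-5-(3,4,5-trimethoxyphenyl)pentanoate | C=CCOC(=O)CC(=O)CC(=O)c1cc(OC)c(OC)c(OC)c1
A1 | alternative 1 | 7-(benzyloxy)-4-chloro-6-methoxy-2-(3,4,5-trimethoxyphenyl)-2H-chromene (racemic) | COc1cc2c(cc1OCc1ccccc1)OC(c1cc(OC)c(OC)c(OC)c1)C=C2Cl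
A2 | alternative 1 | 2-(benzyloxy)-4-{[3-chloro-1-(3,4,5-trimethoxyphenyl)prop-2-yn-1-yl]oxy}-1-methoxybenzene (racemic) | COc1ccc(OC(C#CCl)c2cc(OC)c(OC)c(OC)c2)cc1OCc1ccccc1
A3 | alternative 2 | 5-tert-butoxy-2-[1-(tert-butyldimethylsilyloxy)-3-(3,4,5-trimethoxyphenyl)prop-2-yn-1-yl]-4-methoxyphenol (racemic) | CC(C)(C)Oc1cc(O)c(C(O[Si](C)(C)C(C)(C)C)C#Cc2cc(OC)c(OC)c(OC)c2)cc1OC
A4 | alternative 2 | pentacarbonyl[(1-tert-butoxyvinyl)(methoxy)carbene]chromium, (CO)5Cr=C(OMe)C(OtBu)=CH2 | COC(C(=C)OC(C)(C)C)=[Cr](=C=O)(=C=O)(=C=O)(=C=O)=C=O
A5 | alternative 2 | tert-butyldimethyl{[1-(3,4,5-trimethoxyphenyl)penta-1,4-diyn-3-yl]oxy}silane (racemic) | C#CC(O[Si](C)(C)C(C)(C)C)C#Cc1cc(OC)c(OC)c(OC)c1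
A6 | alternative 3 | 7-(benzyloxy)-6-hydroxy-2-(3,4,5-trimethoxyphenyl)-4H-chromen-4-one | O=c1cc(-c2cc(OC)c(OC)c(OC)c2)oc2cc(OCc3ccccc3)c(O)cc12
A7 | alternative 3 | 1-[4-(benzyloxy)-3-hydroxyphenyl]-3-(3,4,5-trimethoxyphenyl)propane-1,3-dione | O=C(CC(=O)c1cc(OC)c(OC)c(OC)c1)c1ccc(OCc2ccccc2)c(O)c1
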